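Slowness in this flask comes as two clocks, and both run on the coupling partner.

    substrate + coupling partner + free catalyst → free catalyst + target (k1 = 3.24 M⁻² s⁻¹)
    coupling partner + free catalyst → spent catalyst (k2 = 0.00163 M⁻¹ s⁻¹)
substrate 0.078 M; coupling partner 0.117 M; free catalyst 0.39 mM
1. apparent order in coupling partner when 50% of the substrate are converted (percent change of the rate of making target for one percent more coupling partner charged)

At the charged amounts, substrate falls by a factor e in 1.88 h, but free catalyst lasts 1.46 h on average. So in this flask free catalyst dies faster than substrate goes. The ratio of the two clocks is the catalyst budget, 0.775: the ln of the fall in substrate that the whole catalyst charge can pay for. The coupling partner stands in both clocks, so it drops out of the budget.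

Spending follows in proportion. At 50% conversion the cost is ln of the fall, 0.693, so this reckoning leaves 10.6% of the free catalyst, and the partner charge does not enter the sum. With substrate and free catalyst held at that conversion, one percent more partner acts through the partner still present. That is the charge less 0.0390 M used on substrate, with the bite of step 2 set aside, so the order is 1.50.

The forecast stood higher, at 1.507, holding that “catalyst remaining depends only on substrate conversion”.

The simulation gives 1.5.

This flask reaches that conversion at 4.37 h, with a rate of 0.00146 M h⁻¹. The budget puts the free catalyst there at 10.6% of its charge, so sparing the catalyst should multiply the rate by 9.43. In the run without step 2, the rate at that conversion is the actual one multiplied by 9.49.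

(The constants were set for the occasion; the flask was simulated.)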